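## Structural features

- Target 21 is a single six-membered carbocycle, a cyclohex-2-en-1-one. C1 is the ketone, C2 carries the hydroxymethyl carbon C7, C3 is the vinylic CH, C4 bears a propanoate, C5 an isopropyl group and C6 an (E)-4-hydroxy-2-methylbut-2-enoate.
- C4, C5 and C6 are three contiguous stereocentres (4S,5S,6R). The C4 oxygen is cis to the isopropyl group and the C6 oxygen is trans to it.
- C1 and C4 are para-related oxygenated carbons at different oxidation levels (ketone and carbinol). O4 and O6 carry two different acyl groups, and two primary allylic hydroxyls (on C7 and on the side chain) stay free.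
- The fragile groups are the α-acyloxy ketone at C6 (enolisable, open to acyl migration), the γ-acyloxy enone and the conjugated E-enoate. Loss of propanoic acid across C4–C5 followed by enolisation would give a phenol, so base is a hazard throughout.
- The carbon skeleton is simple. The real difficulty is absolute control of the trans C5/C6 and cis C4/C5 relationships, together with telling C1 from C4 and O4 from O6.
- The key step exploits the para relationship of C1 and C4, which is that of a quinone monoketal, and the unsubstituted C5=C6 enone of that dienone. Conjugate addition at C5 and enolate oxygenation at C6 build the trans pair; the C2 substituent (the future C7) shields the other enone, and the C4 ketal stores a carbonyl for later reduction.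

## Logic of the disconnections

**21 to 20.** The two O–Si bonds on the primary allylic oxygens (O7 and the side-chain oxygen) are cut. Both hydroxyls must stay silent during every acylation and oxidation, and one acidic fluoride treatment at the end releases them together. The forward step must spare two esters, the enone and the enolisable C6 centre.

**20 to 14 and 18.** The O6–acyl bond is cut, making the route convergent. The C6 ester is introduced last because an acyloxy group on C6 would be a β-leaving group while C4 is a ketone (the stage of 10), and an unsaturated ester would be exposed to the hydride steps. The forward step must acylate a hindered α-ketol without epimerising C6 or isomerising the enoate; activation as 19 answers this.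

**18 to 17 to 15 and 16.** The ester C–O bond and then the C2=C3 double bond of the side chain are cut. A stabilised ylide supplies the E geometry, and both fragments are commercial. The hydrolysis must not remove the silyl ether.

**14 to 13 to 12.** The C1 carbonyl is traced back to a carbinol and the two free hydroxyls to triethylsilyl ethers. C1 has to be a carbinol for as long as C4 is a ketone, so it is reoxidised only once C4 is fixed as its ester. The forward steps need silyl cleavage that leaves the tert-butyldiphenylsilyl ether alone and an oxidant that takes the allylic C1 hydroxyl but not the saturated C6 hydroxyl.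

**12 to 11 to 10.** The O4–propanoyl bond and then the C4–H bond are cut. A ring ketone next to the isopropyl-bearing carbon lets the C4 configuration be set by the choice of hydride. The forward reduction must deliver hydride to the face opposite to isopropyl (equatorial attack) and in the 1,2 mode.

**10 to 9 to 8 to 7.** The C4 carbonyl is traced to the dimethyl ketal, the silyl ethers to a diol, and the C1–H bond to the C1 ketone. This is a 1,4-carbonyl transposition. If the ketal were opened while C1 was still a ketone, an ene-1,4-dione would form; it would tautomerise to a hydroquinone and erase C5 and C6. The forward steps need a 1,2-reduction of the enone, a mask that does not depend on the C1 configuration, and a ketal hydrolysis milder than silyl ether cleavage.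

**7 to 4 and 5.** The C5–isopropyl bond and the C6–O bond are cut in one operation, through 6. This removes both stereocentres and leads back to an achiral, flat dienone. The forward step needs facial control at C5 by a chiral catalyst, attack at C5 and not C3, and oxygen delivery anti to the new isopropyl group.

**4 to 3 to 2 to 1.** The two ketal C–O bonds are traced to a para-methoxyphenol, the O–Si bond to a benzylic alcohol, and the alcohol to an aldehyde. All ring carbons and C7 then come from one commercial arene. The forward steps need selective silylation of the benzylic hydroxyl beside the phenol and para-selective oxidative methoxylation.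

## Other disconnections considered

**Alternative 1:** The ring is cut at C4–C5 and C1–C6. In the forward sense 3-hydroxy-2-pyrone A1 and (E)-5-methylhex-3-en-2-one A2 would combine under a cinchona-derived bifunctional base in a [4+2] cycloaddition to the bridged lactone A3.

- In favour: one metal-free step would close the carbocycle, place the C2=C3 double bond and set C4, C5 and C6 with the right relative sense. The lactone oxygen on C4 is cis to isopropyl, and the E-enone fixes isopropyl trans to the C6 substituent. On the C4 stereocentre this is better than the chosen plan, which sets C4 by a later hydride reduction.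
- Against: the C6 substituent in A3 is an acetyl group, so a Baeyer–Villiger oxidation would be needed beside a strained alkene. The lactone carbonyl on C1 is an extra carbon that must be excised by oxidative decarboxylation to reveal the ketone. C7 is absent and would have to be added late by a Morita–Baylis–Hillman reaction on a base-sensitive enone. A β-isopropyl enone is a sluggish dienophile, and the bicyclic lactone can lose CO2 on warming.
- Comparison: the chosen plan has every ring carbon and C7 in place from the arene and needs no C–C cleavage. It pays for this with a carbonyl transposition. The two plans are about equal in length, with the alternative carrying more steps of uncertain chemoselectivity.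

**Alternative 2:** The ring is cut at C3–C4. The acyclic Z-iodoenone aldehyde A4 would be treated with CrCl2 and catalytic NiCl2; the vinylchromium species would add to the aldehyde and close the ring as the γ-hydroxy enone A5.

- In favour: the closure would deliver the C1 ketone and the C4 carbinol at their final oxidation levels, with O4 free and O6 already distinguished as its 4-methoxybenzyl ether. Only propanoylation, ether cleavage, esterification and desilylation would remain. On economy after the key step this is clearly better than the chosen plan.
- Against: A4 needs acyclic stereocontrol for C5 and C6 and carries both as epimerisable centres (α to the aldehyde and α to the ketone). It also carries a β-iodo enone whose Z geometry can be lost by addition–elimination. The C4 configuration would be set in the C–C bond formation with little leverage, and a wrong epimer could not be corrected by oxidation and reduction without passing through the unstable ene-1,4-dione. Divalent chromium is needed in large excess.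
- Comparison: the chosen plan sets C5 by a catalyst and C6 and C4 by substrate control on a ring, where the facial bias is easier to predict and C4 can still be inverted. The alternative is equal in the number of stereocentres set per step and shorter after ring closure, but longer and less secure before it.

**Alternative 3:** The ring is cut at C2–C3. The C-isopropyl hex-5-enopyranoside A6 would be treated with catalytic Hg(OCOCF3)2 in aqueous acetone. Oxymercuration of the enol ether, opening to a mercurio-ketone aldehyde and intramolecular aldol addition would give the β-hydroxy cyclohexanone A7.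

- In favour: the absolute configuration would come from the chiral pool, O4 and O6 would be distinguished as propanoate and 4-methoxybenzyl ether before the ring exists, and the closure is a reliable catalytic process. Dehydration of A7 would place the enone correctly without any redox transposition. On the certainty of absolute configuration and on the C1/C4 oxidation pattern the alternative is the equal or the better of the chosen plan.
- Against: a 3-C-isopropyl sugar of the required configuration needs a long sequence of protection and branching steps. C7 would again have to be added to the enone late under nucleophilic catalysis, with the C4 propanoate at risk. Divalent mercury is undesirable.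
- Comparison: the chosen plan is shorter, forms both a C–C and a C–O bond in its key step, and carries C7 from the start. The alternative replaces the catalyst-controlled step by chiral-pool certainty at the price of length.

Key step: step 4

Remarks on the chemistry (assumptions, one line each):

- The ring locants C1 to C7 of the target are used for every ring compound, also where systematic numbering would differ, and CIP descriptors refer to these locants.
- The hydroxy ketal 7 is (5R,6R) under CIP rules because the C4 ketal carbon outranks C6; a 5S label would describe the C5 epimer. The C5 descriptor changes between R and S along the route (S in 11, 12, 20, 21) only through changes in substituent priority.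
- O7 carries tert-butyldiphenylsilyl and not the smaller tert-butyldimethylsilyl group, because it must survive the acidic steps 3, 7 and 10; the skeleton of 4 and 7 is unchanged.
- The ligand L is (S,R,R)-O,O'-(1,1'-binaphthalene-2,2'-diyl)-N,N-bis(1-phenylethyl)phosphoramidite. It is expected to deliver isopropyl to C5 in the spatial sense in which ethyl enters cyclohex-2-enone to give (S)-3-ethylcyclohexanone, which corresponds to 5R in 6 and 7; the (R,S,S) antipode is used if the dienone responds in the opposite sense.
- C1 is a temporary stereocentre in 8 to 13. The 1R (trans-diol) epimer expected from step 5 is drawn; the 1S epimer would converge at 14.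

## Route

Step 1
Reactants: 1 2-hydroxy-5-methoxybenzaldehyde
Product: 2 2-(hydroxymethyl)-4-methoxyphenol
Conditions: NaBH4, MeOH, 0 °C
Reagents that add atoms: none
Why: Borohydride reduction of an aryl aldehyde; the phenol and the aryl methyl ether are inert to hydride.

Step 2
Reactants: 2 2-(hydroxymethyl)-4-methoxyphenol
Product: 3 2-[(tert-butyldiphenylsilyloxy)methyl]-4-methoxyphenol
Conditions: TBDPSCl (1.05 equiv), imidazole, CH2Cl2, 0 °C
Reagents that add atoms: tert-butyl(chloro)diphenylsilane, CC(C)(C)[Si](Cl)(c1ccccc1)c1ccccc1
Why: Silyl ether formation; under imidazole the primary benzylic hydroxyl should react much faster than the un-ionised, hydrogen-bonded phenol, and the bulky chlorosilane sharpens this preference.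

Step 3
Reactants: 3 2-[(tert-butyldiphenylsilyloxy)methyl]-4-methoxyphenol
Product: 4 2-[(tert-butyldiphenylsilyloxy)methyl]-4,4-dimethoxycyclohexa-2,5-dien-1-one
Conditions: PhI(OAc)2, MeOH, 0 °C
Reagents that add atoms: methanol, CO
Why: Oxidative dearomatisation of a para-methoxyphenol; the phenol oxygen binds to iodine and methanol adds at the para carbon that already carries methoxy, giving the cross-conjugated dienone monoketal. The silyl ether should tolerate the acetic acid set free.

Step 4
Reactants: 4 2-[(tert-butyldiphenylsilyloxy)methyl]-4,4-dimethoxycyclohexa-2,5-dien-1-one; 5 diisopropylzinc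
Product: 7 (5R,6R)-2-[(tert-butyldiphenylsilyloxy)methyl]-6-hydroxy-5-isopropyl-4,4-dimethoxycyclohex-2-en-1-one, via isopropylzinc enolate 6 (not isolated)
Conditions: Cu(OTf)2 (2 mol%), L (4 mol%), toluene, −30 °C; then 2-(phenylsulfonyl)-3-phenyloxaziridine, THF, −30 to 0 °C; aq. NH4Cl
Reagents that add atoms: 2-(phenylsulfonyl)-3-phenyloxaziridine, O=S(=O)(c1ccccc1)N1OC1c1ccccc1
Why: Cu(OTf)2 is reduced by the zinc reagent to a monovalent copper–phosphoramidite complex; transmetalation gives an isopropylcopper species that π-binds the unsubstituted C5=C6 enone of 4, adds oxidatively at C5 and eliminates reductively to form the C5–isopropyl bond, releasing the isopropylzinc enolate 6. The enolate carbon C6 then attacks the electrophilic oxygen of the N-sulfonyloxaziridine, the N–O bond breaks and the hemiaminal collapses to the C6 alkoxide and the sulfonimine. The closest known reaction type is the copper/phosphoramidite-catalysed enantioselective 1,4-addition of dialkylzincs (diisopropylzinc included) to cyclohex-2-enones and 4,4-dialkoxycyclohexa-2,5-dienones with electrophilic trapping of the zinc enolate, joined to the oxaziridine hydroxylation of ketone enolates. No ring is closed. C5 is set by the catalyst, since the ligand differentiates the two faces of the C5=C6 bond, and its antipode is available if the sense is opposite to that expected. C6 is set by the substrate, since the oxidant approaches the planar enolate anti to the adjacent C5 isopropyl group, which gives the trans (5R,6R) pair. Regioselectivity for C5 over C3 rests on the C2 silyloxymethyl group, which makes the other enone α-substituted and slower in conjugate addition; copper catalysis suppresses 1,2-addition and the ketal rules out rearomatisation. Excess oxaziridine and THF as cosolvent are used because the zinc enolate is a modest nucleophile and residual carbon–zinc bonds also consume oxidant.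

Step 5
Reactants: 7 (5R,6R)-2-[(tert-butyldiphenylsilyloxy)methyl]-6-hydroxy-5-isopropyl-4,4-dimethoxycyclohex-2-en-1-one
Product: 8 (1R,5R,6R)-2-[(tert-butyldiphenylsilyloxy)methyl]-5-isopropyl-4,4-dimethoxycyclohex-2-ene-1,6-diol
Conditions: NaBH4, CeCl3·7H2O, MeOH, −78 °C; aq. NaHCO3
Reagents that add atoms: none
Why: Luche reduction, which adds hydride 1,2 to the enone. Hydride should enter C1 on the face of the C6 hydroxyl, away from the isopropyl group, to give the trans diol (1R); this centre is temporary. The bicarbonate work-up preserves the ketal, which is now allylic and acid-labile.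

Step 6
Reactants: 8 (1R,5R,6R)-2-[(tert-butyldiphenylsilyloxy)methyl]-5-isopropyl-4,4-dimethoxycyclohex-2-ene-1,6-diol
Product: 9 (1R,5R,6R)-2-[(tert-butyldiphenylsilyloxy)methyl]-5-isopropyl-4,4-dimethoxy-1,6-bis(triethylsilyloxy)cyclohex-2-ene
Conditions: TESCl, imidazole, DMAP (cat.), DMF, 0 °C to rt
Reagents that add atoms: chlorotriethylsilane, CC[Si](Cl)(CC)CC
Why: Silylation of both secondary hydroxyls; an acyclic mask is chosen because it does not depend on the relative configuration of the diol. Triethylsilyl withstands hydride and acylation and is later removed by mild acid that leaves tert-butyldiphenylsilyl untouched.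

Step 7
Reactants: 9 (1R,5R,6R)-2-[(tert-butyldiphenylsilyloxy)methyl]-5-isopropyl-4,4-dimethoxy-1,6-bis(triethylsilyloxy)cyclohex-2-ene
Product: 10 (1R,5R,6R)-2-[(tert-butyldiphenylsilyloxy)methyl]-5-isopropyl-1,6-bis(triethylsilyloxy)cyclohex-2-en-4-one
Conditions: PPTS (cat.), acetone–H2O, 0 °C
Reagents that add atoms: water, O
Why: Acid-catalysed ketal hydrolysis; ionisation gives an allyl-stabilised oxocarbenium ion, so the dimethyl ketal should be cleaved under conditions far milder than those that attack the silyl ethers. The carbonyl now sits at C4, conjugated with C2=C3, and the absence of base keeps the β-silyloxy group on C6 from eliminating.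

Step 8
Reactants: 10 (1R,5R,6R)-2-[(tert-butyldiphenylsilyloxy)methyl]-5-isopropyl-1,6-bis(triethylsilyloxy)cyclohex-2-en-4-one
Product: 11 (1R,4S,5S,6R)-2-[(tert-butyldiphenylsilyloxy)methyl]-5-isopropyl-1,6-bis(triethylsilyloxy)cyclohex-2-en-4-ol
Conditions: LiBH(s-Bu)3, THF, −78 °C; H2O
Reagents that add atoms: none
Why: 1,2-Reduction with a bulky trialkylborohydride. With the C5 isopropyl group equatorial next to the carbonyl, the reagent should attack along the equatorial trajectory on the face opposite to isopropyl, as in the conversion of 2-alkylcyclohexanones into their cis (axial) alcohols; this sets C4 as S with oxygen cis to isopropyl. The substituent on the β-carbon C2 disfavours conjugate reduction.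

Step 9
Reactants: 11 (1R,4S,5S,6R)-2-[(tert-butyldiphenylsilyloxy)methyl]-5-isopropyl-1,6-bis(triethylsilyloxy)cyclohex-2-en-4-ol
Product: 12 (1R,4S,5S,6R)-2-[(tert-butyldiphenylsilyloxy)methyl]-5-isopropyl-1,6-bis(triethylsilyloxy)cyclohex-2-en-4-yl propanoate
Conditions: (EtCO)2O, DMAP (cat.), pyridine, CH2Cl2, 0 °C to rt
Reagents that add atoms: propanoic anhydride, CCC(=O)OC(=O)CC
Why: DMAP-catalysed acylation of the only free hydroxyl; no stereocentre is touched.

Step 10
Reactants: 12 (1R,4S,5S,6R)-2-[(tert-butyldiphenylsilyloxy)methyl]-5-isopropyl-1,6-bis(triethylsilyloxy)cyclohex-2-en-4-yl propanoate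
Product: 13 (1R,4S,5R,6R)-2-[(tert-butyldiphenylsilyloxy)methyl]-1,6-dihydroxy-5-isopropylcyclohex-2-en-4-yl propanoate
Conditions: PPTS, MeOH–CH2Cl2, 0 °C to rt
Reagents that add atoms: none
Why: Acid-catalysed methanolysis of the two triethylsilyl ethers; the tert-butyldiphenylsilyl ether and the propanoate should be inert to pyridinium tosylate at this temperature.

Step 11
Reactants: 13 (1R,4S,5R,6R)-2-[(tert-butyldiphenylsilyloxy)methyl]-1,6-dihydroxy-5-isopropylcyclohex-2-en-4-yl propanoate
Product: 14 (4S,5R,6R)-2-[(tert-butyldiphenylsilyloxy)methyl]-6-hydroxy-5-isopropyl-1-oxocyclohex-2-en-4-yl propanoate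
Conditions: MnO2, CH2Cl2, rt
Reagents that add atoms: none
Why: Allylic oxidation with MnO2; only the C1 hydroxyl is allylic, so the saturated C6 hydroxyl should stay untouched and the enone of the target is regenerated. Short contact with freshly activated oxidant limits any glycol cleavage.

Step 12
Reactants: 15 (tert-butyldimethylsilyloxy)acetaldehyde; 16 ethyl 2-(triphenylphosphoranylidene)propanoate
Product: 17 ethyl (E)-4-(tert-butyldimethylsilyloxy)-2-methylbut-2-enoate
Conditions: CH2Cl2, rt
Reagents that add atoms: none
Why: Wittig reaction of a stabilised ylide, which should give the E-trisubstituted enoate with the silyloxymethyl carbon trans to the ester.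

Step 13
Reactants: 17 ethyl (E)-4-(tert-butyldimethylsilyloxy)-2-methylbut-2-enoate
Product: 18 (E)-4-(tert-butyldimethylsilyloxy)-2-methylbut-2-enoic acid
Conditions: LiOH, THF–H2O, 0 °C to rt; then 1 M HCl to pH 4, 0 °C
Reagents that add atoms: lithium hydroxide, [Li+].[OH-]
Why: Saponification of the ethyl ester; the primary silyl ether should survive dilute hydroxide at low temperature and a brief adjustment to pH 4.

Step 14
Reactants: 14 (4S,5R,6R)-2-[(tert-butyldiphenylsilyloxy)methyl]-6-hydroxy-5-isopropyl-1-oxocyclohex-2-en-4-yl propanoate; 18 (E)-4-(tert-butyldimethylsilyloxy)-2-methylbut-2-enoic acid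
Product: 20 (4S,5S,6R)-2-[(tert-butyldiphenylsilyloxy)methyl]-5-isopropyl-1-oxo-4-(propanoyloxy)cyclohex-2-en-6-yl (E)-4-(tert-butyldimethylsilyloxy)-2-methylbut-2-enoate, via mixed anhydride 19 (not isolated)
Conditions: 2,4,6-Cl3C6H2COCl, Et3N, THF, rt; then 14, DMAP (0.3 equiv), toluene, 0 °C to rt
Reagents that add atoms: none
Why: Yamaguchi esterification; the acid is activated as the mixed anhydride 19, from which DMAP transfers the unsaturated acyl group to the hindered C6 hydroxyl. The C6 configuration (trans to isopropyl, the thermodynamically favoured arrangement) and the E geometry should be retained.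

Step 15
Reactants: 20 (4S,5S,6R)-2-[(tert-butyldiphenylsilyloxy)methyl]-5-isopropyl-1-oxo-4-(propanoyloxy)cyclohex-2-en-6-yl (E)-4-(tert-butyldimethylsilyloxy)-2-methylbut-2-enoate
Product: 21 (4S,5S,6R)-2-(hydroxymethyl)-5-isopropyl-1-oxo-4-(propanoyloxy)cyclohex-2-en-6-yl (E)-4-hydroxy-2-methylbut-2-enoate
Conditions: HF·pyridine, pyridine, THF, 0 °C to rt
Reagents that add atoms: none
Why: Fluoride-mediated cleavage of both primary silyl ethers under acidic, non-basic conditions that should spare the two esters, the enone and the enolisable C6 centre.

## Compound list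

1 | 2-hydroxy-5-methoxybenzaldehyde | COc1ccc(O)c(C=O)c1 | starting material
2 | 2-(hydroxymethyl)-4-methoxyphenol | COc1ccc(O)c(CO)c1 | intermediate
3 | 2-[(tert-butyldiphenylsilyloxy)methyl]-4-methoxyphenol | COc1ccc(O)c(CO[Si](c2ccccc2)(c2ccccc2)C(C)(C)C)c1 | intermediate
4 | 2-[(tert-butyldiphenylsilyloxy)methyl]-4,4-dimethoxycyclohexa-2,5-dien-1-one | COC1(OC)C=CC(=O)C(CO[Si](c2ccccc2)(c2ccccc2)C(C)(C)C)=C1 | intermediate
5 | diisopropylzinc | CC(C)[Zn]C(C)C | starting material
6 | isopropylzinc (5R)-2-[(tert-butyldiphenylsilyloxy)methyl]-5-isopropyl-4,4-dimethoxycyclohexa-1(6),2-dien-1-olate | COC1(OC)C=C(CO[Si](c2ccccc2)(c2ccccc2)C(C)(C)C)C(O[Zn]C(C)C)=C[C@H]1C(C)C | intermediate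
7 | (5R,6R)-2-[(tert-butyldiphenylsilyloxy)methyl]-6-hydroxy-5-isopropyl-4,4-dimethoxycyclohex-2-en-1-one | COC1(OC)C=C(CO[Si](c2ccccc2)(c2ccccc2)C(C)(C)C)C(=O)[C@H](O)[C@H]1C(C)C | intermediate
8 | (1R,5R,6R)-2-[(tert-butyldiphenylsilyloxy)methyl]-5-isopropyl-4,4-dimethoxycyclohex-2-ene-1,6-diol | COC1(OC)C=C(CO[Si](c2ccccc2)(c2ccccc2)C(C)(C)C)[C@@H](O)[C@H](O)[C@H]1C(C)C | intermediate
9 | (1R,5R,6R)-2-[(tert-butyldiphenylsilyloxy)methyl]-5-isopropyl-4,4-dimethoxy-1,6-bis(triethylsilyloxy)cyclohex-2-ene | COC1(OC)C=C(CO[Si](c2ccccc2)(c2ccccc2)C(C)(C)C)[C@@H](O[Si](CC)(CC)CC)[C@H](O[Si](CC)(CC)CC)[C@H]1C(C)C | intermediate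
10 | (1R,5R,6R)-2-[(tert-butyldiphenylsilyloxy)methyl]-5-isopropyl-1,6-bis(triethylsilyloxy)cyclohex-2-en-4-one | O=C1C=C(CO[Si](c2ccccc2)(c2ccccc2)C(C)(C)C)[C@@H](O[Si](CC)(CC)CC)[C@H](O[Si](CC)(CC)CC)[C@H]1C(C)C | intermediate
11 | (1R,4S,5S,6R)-2-[(tert-butyldiphenylsilyloxy)methyl]-5-isopropyl-1,6-bis(triethylsilyloxy)cyclohex-2-en-4-ol | O[C@H]1C=C(CO[Si](c2ccccc2)(c2ccccc2)C(C)(C)C)[C@@H](O[Si](CC)(CC)CC)[C@H](O[Si](CC)(CC)CC)[C@H]1C(C)C | intermediate
12 | (1R,4S,5S,6R)-2-[(tert-butyldiphenylsilyloxy)methyl]-5-isopropyl-1,6-bis(triethylsilyloxy)cyclohex-2-en-4-yl propanoate | CCC(=O)O[C@H]1C=C(CO[Si](c2ccccc2)(c2ccccc2)C(C)(C)C)[C@@H](O[Si](CC)(CC)CC)[C@H](O[Si](CC)(CC)CC)[C@H]1C(C)C | intermediate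
13 | (1R,4S,5R,6R)-2-[(tert-butyldiphenylsilyloxy)methyl]-1,6-dihydroxy-5-isopropylcyclohex-2-en-4-yl propanoate | CCC(=O)O[C@H]1C=C(CO[Si](c2ccccc2)(c2ccccc2)C(C)(C)C)[C@@H](O)[C@H](O)[C@H]1C(C)C | intermediate
14 | (4S,5R,6R)-2-[(tert-butyldiphenylsilyloxy)methyl]-6-hydroxy-5-isopropyl-1-oxocyclohex-2-en-4-yl propanoate | CCC(=O)O[C@H]1C=C(CO[Si](c2ccccc2)(c2ccccc2)C(C)(C)C)C(=O)[C@H](O)[C@H]1C(C)C | intermediate
15 | (tert-butyldimethylsilyloxy)acetaldehyde | O=CCO[Si](C)(C)C(C)(C)C | starting material
16 | ethyl 2-(triphenylphosphoranylidene)propanoate | CCOC(=O)C(C)=P(c1ccccc1)(c1ccccc1)c1ccccc1 | starting material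
17 | ethyl (E)-4-(tert-butyldimethylsilyloxy)-2-methylbut-2-enoate | CCOC(=O)/C(C)=C/CO[Si](C)(C)C(C)(C)C | intermediate
18 | (E)-4-(tert-butyldimethylsilyloxy)-2-methylbut-2-enoic acid | OC(=O)/C(C)=C/CO[Si](C)(C)C(C)(C)C | intermediate
19 | (E)-4-(tert-butyldimethylsilyloxy)-2-methylbut-2-enoic 2,4,6-trichlorobenzoic anhydride | O=C(OC(=O)/C(C)=C/CO[Si](C)(C)C(C)(C)C)c1c(Cl)cc(Cl)cc1Cl | intermediate
20 | (4S,5S,6R)-2-[(tert-butyldiphenylsilyloxy)methyl]-5-isopropyl-1-oxo-4-(propanoyloxy)cyclohex-2-en-6-yl (E)-4-(tert-butyldimethylsilyloxy)-2-methylbut-2-enoate | CCC(=O)O[C@H]1C=C(CO[Si](c2ccccc2)(c2ccccc2)C(C)(C)C)C(=O)[C@H](OC(=O)/C(C)=C/CO[Si](C)(C)C(C)(C)C)[C@H]1C(C)C | intermediate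
21 | (4S,5S,6R)-2-(hydroxymethyl)-5-isopropyl-1-oxo-4-(propanoyloxy)cyclohex-2-en-6-yl (E)-4-hydroxy-2-methylbut-2-enoate | CCC(=O)O[C@H]1C=C(CO)C(=O)[C@H](OC(=O)/C(C)=C/CO)[C@H]1C(C)C | target

## Step count and least certain steps

Total step count: 15 (13 on the main line and 2 for the side-chain acid 18). Longest linear sequence: 13 steps (steps 1 to 11, 14 and 15, from 1 to 21).

**Step 4 (key step).**
- Most likely failure: slow oxygen transfer to the weakly nucleophilic zinc enolate, so that simple protonation to the 1,4-adduct competes. The oxidant may also be consumed by residual carbon–zinc bonds, and the enolate may add to the sulfonimine formed. The bulky C2 substituent could in addition erode the facial selectivity at C5.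
- Fallback, from 4 and 5 back to 7: the same copper-catalysed addition is run, but the enolate 6 is silylated with TMSOTf and the trimethylsilyl dienol ether F1 is isolated. Rubottom oxidation of F1 with mCPBA and NaHCO3 in CH2Cl2 should epoxidise the enol ether anti to isopropyl and give the 6-trimethylsilyloxy ketone F2. Citric acid in methanol then desilylates F2 to 7.

**Step 8.**
- Most likely failure: poor facial selectivity at C4. Delivery of hydride along the axial trajectory would give the carbinol trans to isopropyl, and the crowded silyl ethers could distort the ring and weaken the equatorial preference.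
- Fallback, from 10 back to 12: 10 is reduced with NaBH4 and CeCl3·7H2O, a small hydride expected to favour the equatorial 4R alcohol F3. F3 is then subjected to a Mitsunobu reaction with propanoic acid (PPh3, DIAD, toluene), which inverts C4 and installs the propanoate in the same operation.

**Step 14.**
- Most likely failure: sluggish acylation of the hindered C6 hydroxyl, which gives DMAP time to epimerise C6 or shift the α-ketol, or to isomerise the activated enoate.
- Fallback, from 14 back to 20: 14 is acylated with the small, unhindered 2-(diethoxyphosphoryl)propanoic acid (DCC, catalytic DMAP) to give the phosphonate ester F4. Horner–Wadsworth–Emmons olefination of F4 with aldehyde 15 under Masamune–Roush conditions (LiCl, i-Pr2NEt, MeCN) then builds the E-enoate on the ring.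

**Step 2.**
- Most likely failure: incomplete discrimination between the two hydroxyls, with silylation of the phenol or of both positions.
- Fallback, from 2 back to 3: 2 is silylated exhaustively with excess TBDPSCl and imidazole in DMF to the bis-silyl ether F5. The aryl silyl ether of F5, far more labile to base than the alkyl one, is then cleaved selectively with K2CO3 in methanol.

## Further compounds

F1 | step 4 | (5R)-2-[(tert-butyldiphenylsilyloxy)methyl]-5-isopropyl-4,4-dimethoxy-1-(trimethylsilyloxy)cyclohexa-1(6),2-diene | COC1(OC)C=C(CO[Si](c2ccccc2)(c2ccccc2)C(C)(C)C)C(O[Si](C)(C)C)=C[C@H]1C(C)C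
F2 | step 4 | (5R,6R)-2-[(tert-butyldiphenylsilyloxy)methyl]-5-isopropyl-4,4-dimethoxy-6-(trimethylsilyloxy)cyclohex-2-en-1-one | COC1(OC)C=C(CO[Si](c2ccccc2)(c2ccccc2)C(C)(C)C)C(=O)[C@H](O[Si](C)(C)C)[C@H]1C(C)C
F3 | step 8 | (1R,4R,5S,6R)-2-[(tert-butyldiphenylsilyloxy)methyl]-5-isopropyl-1,6-bis(triethylsilyloxy)cyclohex-2-en-4-ol | O[C@@H]1C=C(CO[Si](c2ccccc2)(c2ccccc2)C(C)(C)C)[C@@H](O[Si](CC)(CC)CC)[C@H](O[Si](CC)(CC)CC)[C@H]1C(C)C
F4 | step 14 | (4S,5S,6R)-2-[(tert-butyldiphenylsilyloxy)methyl]-5-isopropyl-1-oxo-4-(propanoyloxy)cyclohex-2-en-6-yl 2-(diethoxyphosphoryl)propanoate (phosphonate α-carbon as a mixture) | CCC(=O)O[C@H]1C=C(CO[Si](c2ccccc2)(c2ccccc2)C(C)(C)C)C(=O)[C@H](OC(=O)C(C)P(=O)(OCC)OCC)[C@H]1C(C)C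
F5 | step 2 | tert-butyl{2-[(tert-butyldiphenylsilyloxy)methyl]-4-methoxyphenoxy}diphenylsilane | COc1ccc(O[Si](c2ccccc2)(c2ccccc2)C(C)(C)C)c(CO[Si](c2ccccc2)(c2ccccc2)C(C)(C)C)c1
A1 | alternative 1 | 3-hydroxy-2H-pyran-2-one | O=c1occcc1O
A2 | alternative 1 | (E)-5-methylhex-3-en-2-one | CC(=O)/C=C/C(C)C
A3 | alternative 1 | 8-acetyl-4-hydroxy-7-isopropyl-2-oxabicyclo[2.2.2]oct-5-en-3-one (endo acetyl, isopropyl syn to the lactone bridge) | O=C2O[C@H]1C=C[C@]2(O)[C@H](C(C)=O)[C@H]1C(C)C
A4 | alternative 2 | (Z)-6-iodo-2-isopropyl-3-(4-methoxybenzyloxy)-4-oxo-5-[(tert-butyldimethylsilyloxy)methyl]hex-5-enal (C2 and C3 as C5 and C6 of the target) | I/C=C(/CO[Si](C)(C)C(C)(C)C)C(=O)[C@H](OCc1ccc(OC)cc1)[C@H](C=O)C(C)C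
A5 | alternative 2 | (4S,5S,6R)-4-hydroxy-5-isopropyl-6-(4-methoxybenzyloxy)-2-[(tert-butyldimethylsilyloxy)methyl]cyclohex-2-en-1-one | O[C@H]1C=C(CO[Si](C)(C)C(C)(C)C)C(=O)[C@H](OCc2ccc(OC)cc2)[C@H]1C(C)C
A6 | alternative 3 | methyl 3,6-dideoxy-3-C-isopropyl-4-O-(4-methoxybenzyl)-2-O-propanoylhex-5-enopyranoside (gulo-type arrangement at C2 to C4, anomeric configuration immaterial) | COC1OC(=C)[C@H](OCc2ccc(OC)cc2)[C@@H](C(C)C)[C@H]1OC(=O)CC
A7 | alternative 3 | 3-hydroxy-5-isopropyl-6-(4-methoxybenzyloxy)-1-oxocyclohexan-4-yl propanoate (C4, C5, C6 as in the target) | CCC(=O)O[C@H]1[C@H](O)CC(=O)[C@H](OCc2ccc(OC)cc2)[C@H]1C(C)C
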